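**The ratio.** The ochre run's last reading, at 20.0 h, gives 47.2 for the selectivity factor, the logarithm of the part of left-handed substrate left divided by the same logarithm for right-handed substrate. At a ratio of one, the mirror-image zero of the scale, the two go together and no excess forms.

common to all: left-handed substrate 0.80 M; right-handed substrate 0.80 M; free catalyst 0.094 mol%

| run | partner | protic impurity | remark | time |
|---|---|---|---|---|
| blue | 0.75 equiv | 0.24 M | run made earlier |  |
| ochre | 1.1 equiv | 0.24 M | run made earlier |  |
| flask | 1.50 equiv | 0.240 M |  | 20 h |

- blue (time / h: left-handed substrate / %, right-handed substrate / %): 1.00: 33.5, 50.0; 3.00: 23.1, 49.2; 6.00: 19.0, 49.1; 8.00: 17.0, 49.1; 12.0: 15.5, 49.1; 15.0: 16.1, 48.6; 20.0: 15.2, 49.0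
- ochre (time / h: left-handed substrate / %, right-handed substrate / %): 1.00: 26.9, 48.9; 3.00: 14.8, 49.1; 6.00: 8.2, 48.3; 8.00: 7.0, 47.6; 12.0: 5.2, 47.8; 15.0: 4.1, 47.0; 20.0: 3.3, 47.2

(standard deviation of a reading: 0.3 percentage points)

- free catalyst is single-handed; left-handed substrate and right-handed substrate are mirror images of each other, charged as a racemate, each of them at the stated concentration
- an excess is the difference of the two amounts in percent of their sum
- an excess is below zero if the other one leads

- part of the left-handed substrate and right-handed substrate charged together that has reacted at 20 h
- excess of left-handed product over right-handed product in the product at 20 h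
- excess of right-handed substrate over left-handed substrate among what is left of the two at 20 h

**Partner budget.** The blue run ends with 0.573 M reacted from 0.600 M of partner, so I book 0.0272 M to the protic impurity. For the flask I reckon a tail of 0.373 M of [partner] once left-handed substrate has taken its 0.80 M.

**Rate.** Over the ochre run's first 1.00 h, left-handed substrate gives a rate constant of 0.903 /M/h per unit of mean [partner], with the catalyst folded in.

**First number.** With a steady tail, the flask's left-handed logarithm at 20 h is the rate constant times tail times time, plus the logarithm of ([left-handed substrate] + tail) over tail: 7.88. Dividing by the ratio gives 57.7% reacted.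

**Weak link.** The tail isn't steady. The blue run's loss, set against its own partner-time, gives a leak of 0.0206 /h, so the tail counts for 16.4 h. The logarithm falls to 6.66, leaving 43.4% of right-handed substrate. With 0.0638% of left-handed substrate, I commit to 56.5% reacted, a product excess of 76.7% and a substrate excess of 99.7%.

**The forecast.** It says 56.9%, 75.8% and 99.6%, a little above my conversion: “About 20% partner remains, which slowly eats the right-handed substrate”.

**The flask.** It gives 55.4%, 79.9% and 99.4%.

    partner + free catalyst + left-handed substrate → free catalyst + left-handed product (k = 1200 /M²/h)
    partner + free catalyst + right-handed substrate → free catalyst + right-handed product (k = 24.0 /M²/h)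
    partner + protic impurity → quenched reagent (k = 0.100 /M/h)
    free catalyst → spent catalyst (k = 0.00270 /h)

**Carried on.** The ratio turns this flask's 0.28% of charged left-handed substrate left into 88.3% of right-handed substrate left, and the flask holds 89%. With 0.600 equiv of partner, the limiting reagent there, down to 0.046% of its charge, that neighbouring flask keeps 44% of its left-handed substrate. From that amount the ratio gives 0.857% of right-handed product and a product excess of 94.1%; that flask holds 0.809% and gives 94.4%.

The data stem from a simulated flask with made-up constants.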